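## Structural features

Compound 22 is a C15 bromo-ether of the bisabolane type with one acetate. A cyclohexane (C5, C6, C7, C22, C21, C20; labels follow the heavy-atom order of the target SMILES) has its 1,4-carbons C7 and C20 spanned by O9–C10–C18, giving a 2-oxabicyclo[3.2.2]nonane, and a 3-bromo-2,2-dimethyltetrahydropyran (C10, C11, C12, C14, O17, C18) is cis-fused onto the C10–C18 bond. Seen the other way, a pyran and an oxepane (O9, C7, C22, C21, C20, C18, C10) share C10–C18, and the two-carbon unit C5–C6 bridges oxepane positions 2 (C7) and 5 (C20). The seven stereocentres (5S, 7R, 10S, 12S, 18S, 20R, 22R) form two contiguous runs, C22–C7 and C10–C18–C20–C5, joined through O9; C7 and C18 are fully substituted ether carbons, and C12 carries bromine beside the gem-dimethyl carbon C14 with no neighbour to steer it. On the oxepane, the C5–C6 bridge, O17, C11 and the C22 oxygen lie on one face, so the pyran hangs over the C5–C6 bridge, the C5 acetoxy group points toward O17, and the C22 hydroxyl points into the gap between the two carbon bridges. Fragile points are the secondary bromide β to O17 (reductive elimination by zinc or other low-valent metals, hydrogenolysis, forcing base), the tertiary allylic ether carbon C7 before the carbocycle exists (acid ionisation), and the need to keep two hindered secondary oxygens apart, one acetylated (C5) and one free (C22). The real difficulty is the bridged ether around quaternary C7 together with two centres (C12, C20) that have no strong built-in bias. The key step uses the fact that every ring atom except C5 and C6 already belongs to the cis-fused pyran–oxepane, so a vinyl group on C7 and a 1-silyloxyvinyl group on C20, cis on the oxepane, need only lose ethylene to close the cyclohexene with the C5 oxygen already in place.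

## Logic of the disconnections

22 ⇒ 21 ⇒ 20 ⇒ 19. The acetyl C–O bond at C5 and the Si–O bond at C22 are cut, and the C5 carbinol is returned to a ketone. The reason is that the two secondary oxygens must arrive in different forms (ketone and silyl ether) so that only C5 is acylated. The gain is the loss of the C5 stereocentre. The demand is hydride delivery to C5 from the C21 side, which is the open face because the pyran covers the other, and desilylation under conditions that spare the acetate and the bromide.

19 ⇒ 18 ⇒ 17. The C5=C6 bond is cut (hydrolysis of the enol ether backwards, then the metathesis). This removes the carbocycle and the bridge in one stroke and leaves a fused bicycle with two olefinic arms. The demand is that the arms on C7 and C20 are cis and that the oxepane can hold both pseudoaxial. Both centres are therefore fixed earlier by substrate- and reagent-controlled steps, not by equilibration at C20.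

17 ⇒ 16 ⇒ 15. The O–Si bond of the enol ether is cut and the C5 ketone is returned to a terminal alkyne. The reason is a design correction: a C5 carbonyl (or its hemiketal with O9) would compete as an oxygen nucleophile in the acid step that makes 14, so C5 is carried through that step as an alkyne. The demand is a Markovnikov hydration that leaves the C7 vinyl group alone and a kinetic enolisation at the methyl group only.

15 ⇒ 14 ⇒ 13 ⇒ 12. The C7–O9 bond is cut. Backwards this gives a vinyl epoxide and then a (Z)-diene, so C7 and C22 both derive from one reagent-controlled epoxidation. The gain is the oxepane and two stereocentres. The demand is attack at the tertiary allylic carbon with clean inversion, and a Z olefin so that the C22 oxygen and the vinyl group end cis.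

12 ⇒ 11 ⇒ 10 ⇒ 9. The C5≡C bond is cut back to a lactone carbonyl (one-carbon homologation through the lactol), and the diene is returned to an enyne. The lactone ties O9 to C5, so C10–OH needs no protecting group until the moment it is required as nucleophile. The demand is that C20, α to the transient aldehyde, does not epimerise, and that the semihydrogenation stops at the diene.

9 ⇒ 8. The O17–C14 and C12–Br bonds are cut (bromoetherification). The pyran, the bromide and the gem-dimethyl carbon all come from a prenyl group. The demand is 6-endo closure and the correct face at C12. The enyne must be a poorer bromonium acceptor than the prenyl olefin, which is why the alkyne is reduced only afterwards.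

8 ⇒ 7 + 2. The C20–C21 bond is cut (enolate alkylation). The whole C21–C22–C7–C6 arm is bought with its Z geometry. The demand is facial control at C20, supplied by the tertiary lithium alkoxide of the β-hydroxy lactone dianion.

7 ⇒ 5 (through 6). The C18–C20 bond and the lactone acyl–O9 bond are cut (acetate aldol, lactonisation). The gain is the C18 quaternary centre. The demand is chelation control by the free C10 hydroxyl.

5 ⇒ 3 (through 4) and 2 ⇒ 1. The C10–O9 bond is cut back to an enamine-catalysed α-oxygenation of the commercial ketone, and the C–Br bond of the allylic bromide back to the commercial Z-enynol. The demand is reaction at the methylene and not the methyl side of 3, and retention of the Z geometry in 2.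

## Other disconnections considered

Alternative 1: The cut is O17–C14, with the pyran traced back to a furan. In the forward direction the 5-methylfuryl tertiary carbinol A2 is oxidised (for example with NBS in wet THF), the furan opens and the C18 hydroxyl closes on C14 to give the pyranone hemiketal A1.
- In favour: the oxidative ring expansion is one of the most dependable pyran syntheses, it delivers the C10 oxygen as a ketone, and the carbocycle with C5 and C20 comes from a pre-formed cyclohexene.
- Against: A1 has one methyl on C14 and no bromine. The second methyl needs a C-glycoside-type addition at the hemiketal, the C12 bromide must be installed on an existing ring next to a quaternary carbon, and the C10 ketone must be reduced selectively. C18 arises from addition of a furyl metal to a methyl ketone next to C20 with little control, and the C7–O9 ether still has to be closed late on a crowded system.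
- Comparison: on structure this plan is the better one in that no medium-ring-spanning closure of the carbocycle is needed. On mechanism the chosen plan is stronger, because bromine, gem-dimethyl carbon and pyran come from one bromoetherification and C18 from a chelate. Step economy is about equal at best.

Alternative 2: The cuts are C6–C7 and C5–C20. In the forward direction the vinylsilyl ether of the ortho-quinol dienone A4 undergoes a tethered intramolecular Diels–Alder reaction to the oxasilolane-fused bicyclo[2.2.2]octenone A3.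
- In favour: two C–C bonds, the carbocycle and the relative configuration of C5, C7, C18 and C20 come from a flat precursor in one concerted step, and oxidation of the C–Si bond gives the C5 oxygen with retention. On stereocentres built per step, and in avoiding any hydride-face question at C5, this plan is better than the chosen one.
- Against: dienones of this kind dimerise readily, and absolute configuration needs an asymmetric dearomatisation or a resolution. O9 must then be inserted between C7 and C10 by Baeyer–Villiger oxidation, where migration of the oxygen-bearing quaternary C18 is at least as likely. The whole bromopyran has to be grafted onto the resulting lactone.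
- Comparison: the pericyclic step is more predictable than a bridging metathesis, but the skeleton it gives is one oxygen short and needs ring expansion. The plan starts fast and ends long.

Alternative 3: The cut is C10–C18. In the forward direction SmI2 reduces the methyl ketone of the keto alkoxyacrylate A6 and the ketyl adds to the acrylate β-carbon, giving the bridged hydroxy ester A5.
- In favour: ketyl addition to β-alkoxyacrylates is a well-tried way to cyclic ethers, the chelated transition state sets C10 and C18 together, and the conditions are neutral. The key step creates a C–C bond and two stereocentres where the chosen key step creates none, so on that count it is the better one.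
- Against: A6 is itself a cyclohexane with four stereocentres and a tertiary alkoxyacrylate on C7. The closure must bridge a six-membered ring through 1,4-diaxial arms, outside the usual fused-ring scope. The bromopyran must still be built afterwards from the ester, so the least controllable step (bromoetherification) comes last instead of early.
- Comparison: it is equal to the chosen plan in relying on one uncertain bridging closure, weaker in where the bromide is introduced, and no shorter.

Key step: step 14

Remark on the chemistry: atom labels (C5, C7, O9 and so on) follow the heavy-atom order of the target SMILES throughout. Lactol 11 is carried as an anomeric mixture. D-proline, nitrosobenzene, the D-fructose-derived Shi ketone, the Ohira–Bestmann reagent and 2,4,4,6-tetrabromocyclohexa-2,5-dien-1-one (TBCO) are taken as purchased reagents. Compounds 17 and 18 carry the configuration of 22 at C7, C10, C12, C18, C20 and C22.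

## Route

Step 1
Reactants: 1 (2Z)-3-methylpent-2-en-4-yn-1-ol
Product: 2 (2Z)-1-bromo-3-methylpent-2-en-4-yne
Conditions: PBr3 (0.4 equiv), pyridine (cat.), Et2O, −10 → 0 °C
Reagents that add atoms: phosphorus tribromide, BrP(Br)Br
Why: Bromination of a primary allylic alcohol through its phosphite (SN2 by bromide); low temperature and a neutral work-up should keep the Z-enyne geometry, and the bromide is used directly.

Step 2
Reactants: 3 6-methylhept-5-en-2-one (sulcatone)
Product: 5 (3S)-3-hydroxy-6-methylhept-5-en-2-one, via aminoxy ketone 4 (not isolated)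
Conditions: 3 (3 equiv), PhNO (slow addition), D-proline (20 mol%), DMSO, rt; then CuSO4·5H2O (30 mol%), MeOH, 0 °C
Reagents that add atoms: nitrosobenzene, O=Nc1ccccc1
Why: Proline-catalysed α-aminoxylation (enamine catalysis): the more substituted enamine attacks the nitroso oxygen on the face fixed by hydrogen bonding to the carboxylic acid, and D-proline should give the 3S centre (C10). Copper-catalysed N–O cleavage then frees the α-hydroxy ketone without touching that centre.

Step 3
Reactants: 5 (3S)-3-hydroxy-6-methylhept-5-en-2-one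
Product: 7 (4S,5S)-4-hydroxy-4-methyl-5-(3-methylbut-2-en-1-yl)oxolan-2-one, via dihydroxy ester 6 (not isolated)
Conditions: EtOAc, LiN(i-Pr)2 (3 equiv), THF, −78 °C; MgBr2·OEt2; 5, −78 °C; AcOH; then PPTS (cat.), CH2Cl2, rt
Reagents that add atoms: ethyl acetate, CCOC(C)=O
Why: Chelation-controlled acetate aldol addition (Cram cyclic model): the metal alkoxide of C10–OH chelates the ketone and the enolate adds anti to the prenyl CH2, setting C18 (S). The secondary C10 hydroxyl then closes the γ-lactone, which ties up O9 and C5 without a protecting group and leaves only the tertiary hydroxyl free.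

Step 4
Reactants: 7 (4S,5S)-4-hydroxy-4-methyl-5-(3-methylbut-2-en-1-yl)oxolan-2-one; 2 (2Z)-1-bromo-3-methylpent-2-en-4-yne
Product: 8 (3S,4S,5S)-4-hydroxy-4-methyl-5-(3-methylbut-2-en-1-yl)-3-[(2Z)-3-methylpent-2-en-4-yn-1-yl]oxolan-2-one
Conditions: LiN(i-Pr)2 (2.2 equiv), THF, −78 → −40 °C; 2, DMPU, −78 → −30 °C; aq. NH4Cl
Reagents that add atoms: none
Why: Fráter–Seebach-type alkylation of a β-hydroxy lactone dianion: the allylic bromide should enter anti to the lithium alkoxide on C18 and anti to the prenyl group on C10, which places C21 cis to the C18 methyl and sets C20. The alkoxide is a poor leaving group, so β-elimination is not expected.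

Step 5
Reactants: 8 (3S,4S,5S)-4-hydroxy-4-methyl-5-(3-methylbut-2-en-1-yl)-3-[(2Z)-3-methylpent-2-en-4-yn-1-yl]oxolan-2-one
Product: 9 (3S,3aS,6S,7aS)-6-bromo-3a,5,5-trimethyl-3-[(2Z)-3-methylpent-2-en-4-yn-1-yl]hexahydro-2H-furo[3,2-b]pyran-2-one
Conditions: TBCO (1.1 equiv), MeNO2, 0 °C → rt, dark
Reagents that add atoms: 2,4,4,6-tetrabromocyclohexa-2,5-dien-1-one, O=C1C(Br)=CC(Br)(Br)C=C1Br
Why: 6-endo bromoetherification: the C18 hydroxyl opens the bromonium ion at the tertiary C14 (Markovnikov), anti to bromine. A chair transition state with bromine equatorial, the C18 methyl axial and the branched C20 equatorial should favour the 12S epimer. The conjugated enyne is a much poorer bromonium acceptor than the isolated prenyl olefin.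

Step 6
Reactants: 9 (3S,3aS,6S,7aS)-6-bromo-3a,5,5-trimethyl-3-[(2Z)-3-methylpent-2-en-4-yn-1-yl]hexahydro-2H-furo[3,2-b]pyran-2-one
Product: 10 (3S,3aS,6S,7aS)-6-bromo-3a,5,5-trimethyl-3-[(2Z)-3-methylpenta-2,4-dien-1-yl]hexahydro-2H-furo[3,2-b]pyran-2-one
Conditions: H2 (1 atm, 1 equiv uptake), Pd/CaCO3 poisoned with Pb(OAc)2 (Lindlar catalyst), quinoline, EtOAc, rt
Reagents that add atoms: none
Why: Lindlar semihydrogenation of the terminal alkyne of the conjugated enyne to the vinyl group; the poisoned catalyst should leave the trisubstituted olefin, the lactone and the alkyl bromide alone. Zinc-based reductions are avoided because they would cleave the β-bromo ether.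

Step 7
Reactants: 10 (3S,3aS,6S,7aS)-6-bromo-3a,5,5-trimethyl-3-[(2Z)-3-methylpenta-2,4-dien-1-yl]hexahydro-2H-furo[3,2-b]pyran-2-one
Product: 11 (3S,3aS,6S,7aS)-6-bromo-3a,5,5-trimethyl-3-[(2Z)-3-methylpenta-2,4-dien-1-yl]hexahydro-2H-furo[3,2-b]pyran-2-ol (anomers)
Conditions: i-Bu2AlH (1.2 equiv), CH2Cl2, −78 °C; aq. KNaC4H4O6
Reagents that add atoms: none
Why: Partial reduction of a lactone to the lactol; the tetrahedral aluminate is stable at −78 °C, so over-reduction to the diol is not expected.

Step 8
Reactants: 11 (3S,3aS,6S,7aS)-6-bromo-3a,5,5-trimethyl-3-[(2Z)-3-methylpenta-2,4-dien-1-yl]hexahydro-2H-furo[3,2-b]pyran-2-ol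
Product: 12 (2S,3S,5S)-5-bromo-2,6,6-trimethyl-2-[(3R,5Z)-6-methylocta-5,7-dien-1-yn-3-yl]oxan-3-ol
Conditions: dimethyl (1-diazo-2-oxopropyl)phosphonate (2 equiv), K2CO3, MeOH, 0 °C → rt
Reagents that add atoms: dimethyl (1-diazo-2-oxopropyl)phosphonate, CC(=O)C(=[N+]=[N-])P(=O)(OC)OC
Why: Ohira–Bestmann (Seyferth–Gilbert) homologation of the open hydroxy-aldehyde form of the lactol. It frees C10–OH and turns C5 into an alkyne carbon, a ketone precursor that cannot act as an oxygen nucleophile in step 10. Mild carbonate base and the hindered C20 should keep the α-centre intact.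

Step 9
Reactants: 12 (2S,3S,5S)-5-bromo-2,6,6-trimethyl-2-[(3R,5Z)-6-methylocta-5,7-dien-1-yn-3-yl]oxan-3-ol
Product: 13 (2S,3S,5S)-5-bromo-2-{(2R)-1-[(2R,3S)-3-ethenyl-3-methyloxiran-2-yl]but-3-yn-2-yl}-2,6,6-trimethyloxan-3-ol
Conditions: D-fructose-derived Shi ketone (30 mol%), KHSO5 (as 2KHSO5·KHSO4·K2SO4), K2CO3, Bu4NHSO4, MeCN–CH2(OMe)2/aq. Na2B4O7 buffer (pH 10.5), 0 °C
Reagents that add atoms: potassium peroxymonosulfate, [K+].[O-]S(=O)(=O)OO
Why: Shi asymmetric epoxidation (chiral dioxirane, spiro transition state): the trisubstituted, more electron-rich olefin of the diene reacts, the alkyne is inert, and the D-fructose-derived ketone should give the (2R,3S)-oxirane (C22 R, C7 S) by reagent control.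

Step 10
Reactants: 13 (2S,3S,5S)-5-bromo-2-{(2R)-1-[(2R,3S)-3-ethenyl-3-methyloxiran-2-yl]but-3-yn-2-yl}-2,6,6-trimethyloxan-3-ol
Product: 14 (3S,4aS,6R,7R,9R,9aS)-3-bromo-6-ethenyl-9-ethynyl-2,2,6,9a-tetramethyloctahydro-2H-pyrano[3,2-b]oxepin-7-ol
Conditions: CSA (10 mol%), CH2Cl2, −40 → 0 °C
Reagents that add atoms: none
Why: Acid-catalysed 7-endo hydroxy-epoxide cyclisation: C10–OH opens the vinyl epoxide at the tertiary, allylic C7 with inversion (C7 becomes R, C22–OH stays R). The methyl and vinyl groups stabilise positive charge at C7, so 6-exo attack at C22 should not compete. With C5 as an alkyne there is no carbonyl oxygen to intercept the epoxide.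

Step 11
Reactants: 14 (3S,4aS,6R,7R,9R,9aS)-3-bromo-6-ethenyl-9-ethynyl-2,2,6,9a-tetramethyloctahydro-2H-pyrano[3,2-b]oxepin-7-ol
Product: 15 tert-butyl{[(3S,4aS,6R,7R,9R,9aS)-3-bromo-6-ethenyl-9-ethynyl-2,2,6,9a-tetramethyloctahydro-2H-pyrano[3,2-b]oxepin-7-yl]oxy}dimethylsilane
Conditions: TBSOTf, 2,6-lutidine, CH2Cl2, −78 → 0 °C
Reagents that add atoms: tert-butyldimethylsilyl trifluoromethanesulfonate, CC(C)(C)[Si](C)(C)OS(=O)(=O)C(F)(F)F
Why: Silylation of the hindered secondary C22 hydroxyl with a silyl triflate and a hindered base; the silyl ether later distinguishes O23 from the C5 oxygen.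

Step 12
Reactants: 15 tert-butyl{[(3S,4aS,6R,7R,9R,9aS)-3-bromo-6-ethenyl-9-ethynyl-2,2,6,9a-tetramethyloctahydro-2H-pyrano[3,2-b]oxepin-7-yl]oxy}dimethylsilane
Product: 16 1-[(3S,4aS,6R,7R,9S,9aS)-3-bromo-7-{[tert-butyl(dimethyl)silyl]oxy}-6-ethenyl-2,2,6,9a-tetramethyloctahydro-2H-pyrano[3,2-b]oxepin-9-yl]ethan-1-one
Conditions: Ph3PAuNTf2 (2 mol%), 1,4-dioxane–H2O, 60 °C
Reagents that add atoms: water, O
Why: Markovnikov hydration of a terminal alkyne catalysed by monovalent gold gives the methyl ketone through the terminal enol, so C20 is not involved. The neutral medium should spare the silyl ether, and the vinyl group on quaternary C7 is a poor partner for enyne cyclisation.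

Step 13
Reactants: 16 1-[(3S,4aS,6R,7R,9S,9aS)-3-bromo-7-{[tert-butyl(dimethyl)silyl]oxy}-6-ethenyl-2,2,6,9a-tetramethyloctahydro-2H-pyrano[3,2-b]oxepin-9-yl]ethan-1-one
Product: 17 tert-butyl{[(3S,4aS,6R,7R,9S,9aS)-3-bromo-6-ethenyl-2,2,6,9a-tetramethyl-9-{1-[(triethylsilyl)oxy]ethenyl}octahydro-2H-pyrano[3,2-b]oxepin-7-yl]oxy}dimethylsilane
Conditions: LiN(i-Pr)2, THF, −78 °C; Et3SiCl, −78 → −40 °C; pH 7 buffer
Reagents that add atoms: chlorotriethylsilane, CC[Si](Cl)(CC)CC
Why: Kinetic enolisation and O-silylation: the amide base removes a methyl proton, far more accessible than the tertiary C20–H flanked by quaternary C18, so the terminal silyl enol ether forms without touching C20.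

Step 14
Reactants: 17 tert-butyl{[(3S,4aS,6R,7R,9S,9aS)-3-bromo-6-ethenyl-2,2,6,9a-tetramethyl-9-{1-[(triethylsilyl)oxy]ethenyl}octahydro-2H-pyrano[3,2-b]oxepin-7-yl]oxy}dimethylsilane
Product: 18 tert-butyl{[(1S,2S,5S,7S,9R,13R)-5-bromo-2,4,4,9-tetramethyl-11-[(triethylsilyl)oxy]-3,8-dioxatricyclo[7.2.2.0^{2,7}]tridec-10-en-13-yl]oxy}dimethylsilane
Conditions: RuCl2(=CHPh)(H2IMes)(PCy3) (second-generation Grubbs catalyst, 10 mol% in two portions), degassed toluene (2 mM), 80 °C, Ar sparge; Et3N-buffered work-up
Reagents that add atoms: none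
Why: Ring-closing olefin metathesis by the Chauvin mechanism: the ruthenium benzylidene should initiate at the monosubstituted C7 vinyl group, the alkylidene at C6 adds across the 1,1-disubstituted enol ether with ruthenium on the terminal CH2, and cycloreversion releases the C5=C6 enol ether and Ru=CH2, which leaves as ethylene. The closest known reaction types are ring-closing metathesis of silyl enol ethers with terminal olefins by second-generation ruthenium carbenes and metathesis closure of bridged bicycles from cis-dialkenyl rings. The ring closed is the six-membered carbocycle C5–C6–C7–C22–C21–C20, formed as a two-carbon bridge across positions 2 and 5 of the oxepane; the result is a bicyclo[3.2.2]nonene with its olefin inside a two-atom bridge, so no bridgehead double bond arises. No stereocentre is created; the step needs the two arms cis, which C7 (invertive epoxide opening, step 10) and C20 (dianion alkylation, step 4) secure, and an oxepane conformer with both arms pseudoaxial, which a seven-membered ring can reach. Productive initiation relies on the vinyl group being far more reactive toward the carbene than the electron-rich enol ether, so the unreactive alkoxy-substituted carbene should form only slowly. High dilution, heat and removal of ethylene favour closure over dimerisation, and base-washed glassware keeps the enol silane from hydrolysing.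

Step 15
Reactants: 18 tert-butyl{[(1S,2S,5S,7S,9R,13R)-5-bromo-2,4,4,9-tetramethyl-11-[(triethylsilyl)oxy]-3,8-dioxatricyclo[7.2.2.0^{2,7}]tridec-10-en-13-yl]oxy}dimethylsilane
Product: 19 (1S,2S,5S,7S,9R,13R)-5-bromo-13-{[tert-butyl(dimethyl)silyl]oxy}-2,4,4,9-tetramethyl-3,8-dioxatricyclo[7.2.2.0^{2,7}]tridecan-11-one
Conditions: 0.1 M HCl, THF–H2O, 0 °C
Reagents that add atoms: none
Why: Acid hydrolysis of a silyl enol ether (protonation at C6, loss of silanol) gives the C5 ketone; the secondary TBS ether is far slower to cleave, and the bridgehead C20 cannot enolise.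

Step 16
Reactants: 19 (1S,2S,5S,7S,9R,13R)-5-bromo-13-{[tert-butyl(dimethyl)silyl]oxy}-2,4,4,9-tetramethyl-3,8-dioxatricyclo[7.2.2.0^{2,7}]tridecan-11-one
Product: 20 (1R,2S,5S,7S,9R,11S,13R)-5-bromo-13-{[tert-butyl(dimethyl)silyl]oxy}-2,4,4,9-tetramethyl-3,8-dioxatricyclo[7.2.2.0^{2,7}]tridecan-11-ol
Conditions: NaBH4, MeOH, −40 → 0 °C
Reagents that add atoms: none
Why: Hydride reduction under steric approach control: the ketone face toward the O9 bridge is covered by O17 and the pyran held over the C5–C6 bridge, so hydride should enter from the C21 side and place the C5 hydroxyl syn to O17 (5S).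

Step 17
Reactants: 20 (1R,2S,5S,7S,9R,11S,13R)-5-bromo-13-{[tert-butyl(dimethyl)silyl]oxy}-2,4,4,9-tetramethyl-3,8-dioxatricyclo[7.2.2.0^{2,7}]tridecan-11-ol
Product: 21 (1R,2S,5S,7S,9R,11S,13R)-5-bromo-13-{[tert-butyl(dimethyl)silyl]oxy}-2,4,4,9-tetramethyl-3,8-dioxatricyclo[7.2.2.0^{2,7}]tridecan-11-yl acetate
Conditions: Ac2O, DMAP (cat.), pyridine, CH2Cl2, rt
Reagents that add atoms: acetic anhydride, CC(=O)OC(C)=O
Why: DMAP-catalysed acylation of the only free hydroxyl; the C22 oxygen is still silylated, so no selectivity problem arises.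

Step 18
Reactants: 21 (1R,2S,5S,7S,9R,11S,13R)-5-bromo-13-{[tert-butyl(dimethyl)silyl]oxy}-2,4,4,9-tetramethyl-3,8-dioxatricyclo[7.2.2.0^{2,7}]tridecan-11-yl acetate
Product: 22 (1R,2S,5S,7S,9R,11S,13R)-5-bromo-13-hydroxy-2,4,4,9-tetramethyl-3,8-dioxatricyclo[7.2.2.0^{2,7}]tridecan-11-yl acetate
Conditions: HF·pyridine, pyridine–THF, 0 °C → rt
Reagents that add atoms: none
Why: Fluoride-mediated desilylation under buffered, non-basic conditions; the acetate and the secondary bromide are stable, and the C5 acetate cannot migrate to the diagonal C22 oxygen.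

## Compound list

1 | (2Z)-3-methylpent-2-en-4-yn-1-ol | C#C/C(C)=C\CO | starting material
2 | (2Z)-1-bromo-3-methylpent-2-en-4-yne | C#C/C(C)=C\CBr | intermediate
3 | 6-methylhept-5-en-2-one (sulcatone) | CC(C)=CCCC(C)=O | starting material
4 | (3S)-6-methyl-3-[(phenylamino)oxy]hept-5-en-2-one | c1ccccc1NO[C@H](C(C)=O)CC=C(C)C | intermediate (not isolated)
5 | (3S)-3-hydroxy-6-methylhept-5-en-2-one | O[C@H](C(C)=O)CC=C(C)C | intermediate
6 | ethyl (3S,4S)-3,4-dihydroxy-3,7-dimethyloct-6-enoate | O[C@@H](CC=C(C)C)[C@@](C)(O)CC(=O)OCC | intermediate (not isolated)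
7 | (4S,5S)-4-hydroxy-4-methyl-5-(3-methylbut-2-en-1-yl)oxolan-2-one | O=C1C[C@](C)(O)[C@H](CC=C(C)C)O1 | intermediate
8 | (3S,4S,5S)-4-hydroxy-4-methyl-5-(3-methylbut-2-en-1-yl)-3-[(2Z)-3-methylpent-2-en-4-yn-1-yl]oxolan-2-one | O=C1[C@@H](C/C=C(C)\C#C)[C@](C)(O)[C@H](CC=C(C)C)O1 | intermediate
9 | (3S,3aS,6S,7aS)-6-bromo-3a,5,5-trimethyl-3-[(2Z)-3-methylpent-2-en-4-yn-1-yl]hexahydro-2H-furo[3,2-b]pyran-2-one | O=C1O[C@H]2C[C@H](Br)C(C)(C)O[C@@]2(C)[C@@H]1C/C=C(C)\C#C | intermediate
10 | (3S,3aS,6S,7aS)-6-bromo-3a,5,5-trimethyl-3-[(2Z)-3-methylpenta-2,4-dien-1-yl]hexahydro-2H-furo[3,2-b]pyran-2-one | O=C1O[C@H]2C[C@H](Br)C(C)(C)O[C@@]2(C)[C@@H]1C/C=C(C)\C=C | intermediate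
11 | (3S,3aS,6S,7aS)-6-bromo-3a,5,5-trimethyl-3-[(2Z)-3-methylpenta-2,4-dien-1-yl]hexahydro-2H-furo[3,2-b]pyran-2-ol (anomers) | OC1O[C@H]2C[C@H](Br)C(C)(C)O[C@@]2(C)[C@@H]1C/C=C(C)\C=C | intermediate
12 | (2S,3S,5S)-5-bromo-2,6,6-trimethyl-2-[(3R,5Z)-6-methylocta-5,7-dien-1-yn-3-yl]oxan-3-ol | O[C@H]1C[C@H](Br)C(C)(C)O[C@@]1(C)[C@@H](C#C)C/C=C(C)\C=C | intermediate
13 | (2S,3S,5S)-5-bromo-2-{(2R)-1-[(2R,3S)-3-ethenyl-3-methyloxiran-2-yl]but-3-yn-2-yl}-2,6,6-trimethyloxan-3-ol | O[C@H]1C[C@H](Br)C(C)(C)O[C@@]1(C)[C@@H](C#C)C[C@H]2O[C@@]2(C)C=C | intermediate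
14 | (3S,4aS,6R,7R,9R,9aS)-3-bromo-6-ethenyl-9-ethynyl-2,2,6,9a-tetramethyloctahydro-2H-pyrano[3,2-b]oxepin-7-ol | C=C[C@@]1(C)O[C@H]2C[C@H](Br)C(C)(C)O[C@@]2(C)[C@@H](C#C)C[C@H]1O | intermediate
15 | tert-butyl{[(3S,4aS,6R,7R,9R,9aS)-3-bromo-6-ethenyl-9-ethynyl-2,2,6,9a-tetramethyloctahydro-2H-pyrano[3,2-b]oxepin-7-yl]oxy}dimethylsilane | C=C[C@@]1(C)O[C@H]2C[C@H](Br)C(C)(C)O[C@@]2(C)[C@@H](C#C)C[C@H]1O[Si](C)(C)C(C)(C)C | intermediate
16 | 1-[(3S,4aS,6R,7R,9S,9aS)-3-bromo-7-{[tert-butyl(dimethyl)silyl]oxy}-6-ethenyl-2,2,6,9a-tetramethyloctahydro-2H-pyrano[3,2-b]oxepin-9-yl]ethan-1-one | C=C[C@@]1(C)O[C@H]2C[C@H](Br)C(C)(C)O[C@@]2(C)[C@@H](C(C)=O)C[C@H]1O[Si](C)(C)C(C)(C)C | intermediate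
17 | tert-butyl{[(3S,4aS,6R,7R,9S,9aS)-3-bromo-6-ethenyl-2,2,6,9a-tetramethyl-9-{1-[(triethylsilyl)oxy]ethenyl}octahydro-2H-pyrano[3,2-b]oxepin-7-yl]oxy}dimethylsilane | C=C[C@@]1(C)O[C@H]2C[C@H](Br)C(C)(C)O[C@@]2(C)[C@@H](C(=C)O[Si](CC)(CC)CC)C[C@H]1O[Si](C)(C)C(C)(C)C | intermediate
18 | tert-butyl{[(1S,2S,5S,7S,9R,13R)-5-bromo-2,4,4,9-tetramethyl-11-[(triethylsilyl)oxy]-3,8-dioxatricyclo[7.2.2.0^{2,7}]tridec-10-en-13-yl]oxy}dimethylsilane | CC[Si](CC)(CC)OC1=C[C@@]2(C)O[C@H]3C[C@H](Br)C(C)(C)O[C@@]3(C)[C@@H]1C[C@H]2O[Si](C)(C)C(C)(C)C | intermediate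
19 | (1S,2S,5S,7S,9R,13R)-5-bromo-13-{[tert-butyl(dimethyl)silyl]oxy}-2,4,4,9-tetramethyl-3,8-dioxatricyclo[7.2.2.0^{2,7}]tridecan-11-one | O=C1C[C@@]2(C)O[C@H]3C[C@H](Br)C(C)(C)O[C@@]3(C)[C@@H]1C[C@H]2O[Si](C)(C)C(C)(C)C | intermediate
20 | (1R,2S,5S,7S,9R,11S,13R)-5-bromo-13-{[tert-butyl(dimethyl)silyl]oxy}-2,4,4,9-tetramethyl-3,8-dioxatricyclo[7.2.2.0^{2,7}]tridecan-11-ol | O[C@H]1C[C@@]2(C)O[C@H]3C[C@H](Br)C(C)(C)O[C@@]3(C)[C@@H]1C[C@H]2O[Si](C)(C)C(C)(C)C | intermediate
21 | (1R,2S,5S,7S,9R,11S,13R)-5-bromo-13-{[tert-butyl(dimethyl)silyl]oxy}-2,4,4,9-tetramethyl-3,8-dioxatricyclo[7.2.2.0^{2,7}]tridecan-11-yl acetate | CC(=O)O[C@H]1C[C@@]2(C)O[C@H]3C[C@H](Br)C(C)(C)O[C@@]3(C)[C@@H]1C[C@H]2O[Si](C)(C)C(C)(C)C | intermediate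
22 | (1R,2S,5S,7S,9R,11S,13R)-5-bromo-13-hydroxy-2,4,4,9-tetramethyl-3,8-dioxatricyclo[7.2.2.0^{2,7}]tridecan-11-yl acetate | CC(=O)O[C@H]1C[C@@]2(C)O[C@H]3C[C@H](Br)C(C)(C)O[C@@]3(C)[C@@H]1C[C@H]2O | target

## Step count and least certain steps

Total: 18 steps. Longest linear sequence: 17 steps (3 → 22, steps 2–18); the one-step preparation of 2 is the only side branch.

**Step 14 (key step).** The most likely failure is that the bridging closure does not turn over. The alkylidene on the neopentyl-type C7 vinyl group must reach an electron-rich 1,1-disubstituted enol ether across the oxepane in a diaxial conformer before the catalyst decays. Dimerisation at the vinyl group and hydrolytic loss of the enol silane are the side processes. Fallback (sets out from 15, comes back at 19): keep the enol ether out of the metathesis. Semihydrogenation of the ethynyl group of 15 (H2, Pd/CaCO3 poisoned with Pb(OAc)2, quinoline) would give the divinyl oxepane F1. Ring-closing metathesis of its two monosubstituted olefins with the same ruthenium carbene would give the bridged cyclohexene F2. Hydroboration (BH3·SMe2, then NaBO3) should put boron on C5, the olefin carbon remote from the quaternary, oxygen-bearing C7, and from the open C21 side, giving the C5 alcohol F3 (expected as the C5 epimer of 20). Dess–Martin oxidation of F3 gives 19.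

**Step 5.** The likely problems are poor facial selectivity at C12 and competing 5-exo closure to a tetrahydrofuran, because the bromonium ion can form on either face with only the chair preference to discriminate. Fallback (sets out from 8, comes back at 9): fix C12 by reagent control and regenerate the bromonium ion stereospecifically. Shi epoxidation of the prenyl olefin of 8 with the D-fructose-derived ketone (the enyne olefin is deactivated) would give the epoxide F4. Bromide opening at the secondary carbon with inversion (Li2NiBr4, THF) would give the bromohydrin F5. Acid-promoted ionisation of the tertiary C14 hydroxyl with bromine participation, and capture of the resulting bromonium ion at C14 by the C18 hydroxyl, returns to 9 with C12 defined.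

**Step 2.** The risks are attack at the methyl side of the ketone, incomplete enantiocontrol for an acyclic ketone, and a nitroso-ene reaction at the prenyl olefin. Fallback (starts from (4R)-4-benzyl-1,3-oxazolidin-2-one instead of 3, comes back at 5): auxiliary-controlled glycolate alkylation. Acylation with [(4-methoxyphenyl)methoxy]acetyl chloride gives the glycolyl imide F6. Its sodium enolate (NaN(SiMe3)2, −78 °C) and prenyl bromide give the alkylated imide F7. MeONHMe·HCl/AlMe3 gives the Weinreb amide F8, MeMgBr gives the PMB-protected ketone F9, and DDQ releases 5.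

**Step 4.** The risks are incomplete alkylation (proton transfer to the dianion, retro-aldol on warming) and loss of facial control if the tertiary alkoxide does not shield its face. Fallback (sets out from 7, comes back at 9): reverse the order of ring formation and alkylation. Bromoetherification of 7 (TBCO) gives the unsubstituted bromo lactone F10, whose lithium enolate (LiN(SiMe3)2, −78 °C) is alkylated with 2. If the electrophile enters syn to O17 and gives the C20 epimer F11, re-enolisation and kinetic protonation from that same face would convert F11 into 9.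

## Further compounds

F1 | step 14 | tert-butyl{[(3S,4aS,6R,7R,9R,9aS)-3-bromo-6,9-diethenyl-2,2,6,9a-tetramethyloctahydro-2H-pyrano[3,2-b]oxepin-7-yl]oxy}dimethylsilane | C=C[C@@]1(C)O[C@H]2C[C@H](Br)C(C)(C)O[C@@]2(C)[C@@H](C=C)C[C@H]1O[Si](C)(C)C(C)(C)C
F2 | step 14 | tert-butyl{[(1R,2S,5S,7S,9R,13R)-5-bromo-2,4,4,9-tetramethyl-3,8-dioxatricyclo[7.2.2.0^{2,7}]tridec-10-en-13-yl]oxy}dimethylsilane | C1=C[C@@]2(C)O[C@H]3C[C@H](Br)C(C)(C)O[C@@]3(C)[C@@H]1C[C@H]2O[Si](C)(C)C(C)(C)C
F3 | step 14 | (1R,2S,5S,7S,9R,11R,13R)-5-bromo-13-{[tert-butyl(dimethyl)silyl]oxy}-2,4,4,9-tetramethyl-3,8-dioxatricyclo[7.2.2.0^{2,7}]tridecan-11-ol | O[C@@H]1C[C@@]2(C)O[C@H]3C[C@H](Br)C(C)(C)O[C@@]3(C)[C@@H]1C[C@H]2O[Si](C)(C)C(C)(C)C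
F4 | step 5 | (3S,4S,5S)-5-{[(2R)-3,3-dimethyloxiran-2-yl]methyl}-4-hydroxy-4-methyl-3-[(2Z)-3-methylpent-2-en-4-yn-1-yl]oxolan-2-one | O=C1[C@@H](C/C=C(C)\C#C)[C@](C)(O)[C@H](C[C@H]2OC2(C)C)O1
F5 | step 5 | (3S,4S,5S)-5-[(2S)-2-bromo-3-hydroxy-3-methylbutyl]-4-hydroxy-4-methyl-3-[(2Z)-3-methylpent-2-en-4-yn-1-yl]oxolan-2-one | O=C1[C@@H](C/C=C(C)\C#C)[C@](C)(O)[C@H](C[C@H](Br)C(C)(C)O)O1
F6 | step 2 | (4R)-4-benzyl-3-{[(4-methoxyphenyl)methoxy]acetyl}-1,3-oxazolidin-2-one | COc1ccc(COCC(=O)N2[C@H](Cc3ccccc3)COC2=O)cc1
F7 | step 2 | (4R)-4-benzyl-3-{(2S)-2-[(4-methoxyphenyl)methoxy]-5-methylhex-4-enoyl}-1,3-oxazolidin-2-one | COc1ccc(CO[C@@H](CC=C(C)C)C(=O)N2[C@H](Cc3ccccc3)COC2=O)cc1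
F8 | step 2 | (2S)-N-methoxy-2-[(4-methoxyphenyl)methoxy]-N,5-dimethylhex-4-enamide | COc1ccc(CO[C@@H](CC=C(C)C)C(=O)N(C)OC)cc1
F9 | step 2 | (3S)-3-[(4-methoxyphenyl)methoxy]-6-methylhept-5-en-2-one | COc1ccc(CO[C@@H](CC=C(C)C)C(C)=O)cc1
F10 | step 4 | (3aS,6S,7aS)-6-bromo-3a,5,5-trimethylhexahydro-2H-furo[3,2-b]pyran-2-one | O=C1O[C@H]2C[C@H](Br)C(C)(C)O[C@@]2(C)C1
F11 | step 4 | (3R,3aS,6S,7aS)-6-bromo-3a,5,5-trimethyl-3-[(2Z)-3-methylpent-2-en-4-yn-1-yl]hexahydro-2H-furo[3,2-b]pyran-2-one | O=C1O[C@H]2C[C@H](Br)C(C)(C)O[C@@]2(C)[C@H]1C/C=C(C)\C#C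
A1 | alternative 1 | 6-(6-hydroxy-2,6-dimethyl-3-oxo-3,6-dihydro-2H-pyran-2-yl)-4-methylcyclohex-3-en-1-yl acetate (C5, C18, C20 as in 22; C14 anomers) | CC(=O)O[C@H]1CC(C)=CC[C@H]1[C@]2(C)OC(C)(O)C=CC2=O
A2 | alternative 1 | 6-[1-hydroxy-1-(5-methylfuran-2-yl)ethyl]-4-methylcyclohex-3-en-1-yl acetate (C5, C18, C20 as in 22) | CC(=O)O[C@H]1CC(C)=CC[C@H]1[C@](C)(O)c2ccc(C)o2
A3 | alternative 2 | oxasilolane-fused 5-methoxy-1,3-dimethylbicyclo[2.2.2]oct-5-en-2-one (C5, C7, C18, C20 as in 22) | C[Si]1(C)O[C@]2(C)C(=O)[C@]3(C)C[C@H]1[C@H]2C=C3OC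
A4 | alternative 2 | 6-[(ethenyldimethylsilyl)oxy]-3-methoxy-2,6-dimethylcyclohexa-2,4-dien-1-one (C18 as in 22) | C=C[Si](C)(C)O[C@@]1(C)C=CC(OC)=C(C)C1=O
A5 | alternative 3 | ethyl 2-oxabicyclo[3.2.2]nonan-3-ylacetate bearing the C18 hydroxyl and methyl, the C5 hydroxyl and the C22 silyl ether (configuration as in 22) | O[C@H]1C[C@@]2(C)O[C@@H](CC(=O)OCC)[C@@](C)(O)[C@@H]1C[C@H]2O[Si](C)(C)C(C)(C)C
A6 | alternative 3 | ethyl (2E)-3-[(4-acetyl-2-{[tert-butyl(dimethyl)silyl]oxy}-5-hydroxy-1-methylcyclohexyl)oxy]prop-2-enoate (C5, C7, C20, C22 as in 22) | CC(=O)[C@@H]1C[C@@H](O[Si](C)(C)C(C)(C)C)[C@](C)(O/C=C/C(=O)OCC)C[C@@H]1O
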